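Count the partner first.

| flask | left-handed substrate | right-handed substrate | partner | protic impurity | free catalyst | remark | time |
|---|---|---|---|---|---|---|---|
| north-west | 0.14 M | 0.14 M | 0.30 equiv | 0.028 M | 0.5 mol% | run made earlier |  |
| east | 0.14 M | 0.14 M | 1.2 equiv | 0.028 M | 0.5 mol% | run made earlier |  |
| north | 0.070 M | 0.070 M | 0.60 equiv | 0.028 M | 0.5 mol% | run made earlier |  |
| green | 0.14 M | 0.14 M | 0.600 equiv | 0.0280 M | 0.5 mol% |  | 2.0 d |
| amber | 0.14 M | 0.14 M | 0.600 equiv | 0.0280 M | 0.5 mol% |  | 6.0 d |

| run | time / h | right-handed substrate / % | left-handed substrate / % | left-handed product / % |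
|---|---|---|---|---|
| north-west | 2.50 | 45.4 | 38.3 | 11.7 |
| north-west | 8.00 | 47.1 | 39.7 | 12.5 |
| north-west | 15.0 | 43.8 | 39.0 | 13.3 |
| north-west | 20.0 | 45.7 | 40.1 | 12.9 |
| north-west | 30.0 | 45.0 | 39.8 | 10.8 |
| north-west | 40.0 | 43.9 | 40.7 | 13.5 |
| east | 2.50 | 34.8 | 9.6 | 41.1 |
| east | 8.00 | 33.0 | 9.8 | 43.5 |
| east | 15.0 | 30.7 | 9.0 | 40.8 |
| east | 20.0 | 28.6 | 10.9 | 43.0 |
| east | 30.0 | 25.9 | 14.1 | 42.9 |
| east | 40.0 | 24.7 | 16.9 | 42.7 |
| north | 3.00 | 47.3 | 32.2 | 16.2 |
| north | 6.00 | 44.4 | 29.1 | 20.8 |
| north | 10.0 | 42.7 | 28.8 | 21.2 |
| north | 20.0 | 40.6 | 30.1 | 20.6 |
| north | 40.0 | 41.7 | 32.6 | 22.6 |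

(each reading ± 1 percentage point)

- the winner by excess of right-handed substrate over left-handed substrate among what is left of the two; "neither" if no more than 2 percentage points parts them (green / amber / neither)
- excess of right-handed substrate over left-handed substrate among what is left of the two at the end, green
- excess of right-handed substrate over left-handed substrate among what is left of the two at the end, amber

- free catalyst is single-handed; left-handed substrate and right-handed substrate are mirror images of each other, charged as a racemate, each of them at the stated concentration
- an excess is the difference of the two amounts in percent of their sum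
- an excess is below zero if the other one leads

1. Charge: green and amber each hold 0.0840 M of partner, less than the 0.280 M of the two substrates together. Partner is therefore the limiting reagent, and each mole of it should take one mole of substrate, so 30.0% of the substrate can react.

2. Entries: the north run has the same share of partner, so it serves as the ledger. At 10.0 h it has lost 21.2% as left-handed substrate and 7.30% as right-handed substrate, both counted on the two substrates charged together.

3. Balance: these entries of the north run leave 1.5 percentage points unaccounted for, close to the scatter of 1 point, so no separate entry for protic impurity can be read.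

4. Closing: the north run then shows an excess of right-handed substrate of 19.4%.

5. Afterwards the two mirror images turn into each other, and the gap between them should shrink first-order. Two readings from each run give 0.0213 h⁻¹ in the north-west run, 0.0410 h⁻¹ in the east run and 0.0141 h⁻¹ in the north run. These three values lie far apart, and this reckoning takes their mean, 0.0254 h⁻¹.

6. That mean gives the gap half-life 27.2 h, the time in which the excess falls to half once the substrate total stands still.

7. This reckoning takes the north reading as the excess of green and amber at 10.0 h, an assumption, since those flasks hold other concentrations. Counted from that time, green has 1.40 half-lives, giving 7.39%. Amber has 4.92, giving 0.642%.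

8. The forecast names green, with 6.5% for green and 0.6% for amber, holding that “the rate tracks the amount of partner spent, not substrate concentration”, whereas this reckoning uses one rate for every run.

9. The flasks give green as the winner, with 7.24% for green and 0.620% for amber.

    partner + free catalyst + right-handed substrate → free catalyst + right-handed product (k = 4580 M⁻² h⁻¹)
    partner + free catalyst → spent catalyst (k = 0.586 M⁻¹ h⁻¹)
    partner + protic impurity → quenched reagent (k = 1.42 M⁻¹ h⁻¹)
    partner + free catalyst + left-handed substrate → free catalyst + left-handed product (k = 22100 M⁻² h⁻¹)
    left-handed substrate ⇌ right-handed substrate (k = 0.0128 h⁻¹)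

Quenched reagent takes 0.00159 M of the 0.0840 M of partner in green and leaves its excess nearly as it is. A flask like amber but with 1.00 equiv of partner, read after the same 4.92 half-lives, shows an excess of 1.24%. Amber holds 0% partner and 23.3% left-handed product at 6.00 d, and 23.3% left-handed product at 60.0 d. Green at 20.0 d has had 17.3 half-lives, and its excess reads 0%. Amber at 60.0 d has had 52.6, with left-handed substrate at 35.3%, right-handed substrate at 35.3% and an excess of 0%.

The readings are calculated on assumed constants.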